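**Plan**

1. Late disconnections: the O5 isobutyrate and the O2 silyl group come off, the C4/C5 syn-diol goes back to an (E)-C4=C5 alkene, and the C13 methylene to a Mannich base.
2. The ten-membered ring (C1–C10) has the C9 ketone 1,6 to C4 on both sides and oxygen on C5. This is the retron of a Grob fragmentation, so the ring is cut back to a trans-decalin (ring A = C4–C9 with a 5-mesylate, ring B = C9, C10, C1, C2, C3, C4) whose fusion bond C4–C9 is absent from the target. Because C10 carries a methyl group next to the C9 carbonyl, C10 can arrive as the inner carbon of a 2-bromoallyl unit, and the C9–C10 bond of ring B is disconnected (vinyl bromide onto the ring-A ketone).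
3. Ring A goes back through the 8-ester (α-bromo ketone), the cis-lactone (epoxide opened by the C7 acetate chain) and a meso 2-allyl-2-methyl-5-(methoxycarbonylmethyl)cyclohexane-1,3-dione to 3,5-dihydroxyphenylacetic acid.
4. Forward order: ring A (steps 1–10), side chain C3–C2–C1–C10 (11–13), ring B by C9–C10 closure (14), C10 methyl and C13 (15–16), fragmentation to the ten-membered ring (17), then methylene lactone, diol, isobutyrate and desilylation (18–21).
5. Stereochemistry: one catalytic reduction desymmetrises the meso dione and fixes C4/C7. C6, C8, C9, C10 and the alkene geometry follow by substrate control. C2 and C4/C5 are set under ligand control, and C2′ is bought.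

Key step: step 14

Numbering used: target numbering throughout (ring C1–C10 with C9 the ketone carbon and C10 its methyl-bearing neighbour; C6/C7 lactone fusion; C11–C13 lactone; C14 on C10; C15 on C4; C2′ in the 2-methylbutanoate). The target is 2S,4S,5S,6R,7S,8S,10S,2′R. For ring A and the decalins, β is the face carrying the C7–C11 bond and α the opposite face.

**Step 1**
Reactants: 1 2-(3,5-dihydroxyphenyl)acetic acid; 2 iodomethane
Product: 4 2-(4-methyl-3,5-dioxocyclohexyl)acetic acid (keto/enol mixture; C4 not defined), via 2-(3,5-dioxocyclohexyl)acetic acid 3 (not isolated)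
Conditions: H2 (4 bar), 5% Rh on Al2O3, NaOH (2.1 equiv), H2O, 50 °C; filter; then MeI (1.3 equiv), dioxane, reflux; then HCl to pH 2
Reagents that add atoms: none
Why: Partial hydrogenation of the resorcinol monoanion stops at the 1,3-dione enolate, and this sodium enolate is C-methylated at its central carbon (C4, bringing in C15) in the same aqueous medium, in which the carboxylate is not alkylated (the classical one-pot passage from a resorcinol to a 2-methylcyclohexane-1,3-dione); no stereocentre is formed.

**Step 2**
Reactants: 4 2-(4-methyl-3,5-dioxocyclohexyl)acetic acid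
Product: 5 methyl 2-(4-methyl-3,5-dioxocyclohexyl)acetate (keto/enol mixture, C4 not defined)
Conditions: H2SO4 (5 mol %), MeOH, reflux; then 1 M aqueous HCl, THF, 25 °C
Reagents that add atoms: methanol, CO
Why: Fischer esterification converts the carboxylic acid into the methyl ester, and the enol methyl ether that forms reversibly at the dione is hydrolysed back by the dilute aqueous acid, which leaves the ester intact.

**Step 3**
Reactants: 5 methyl 2-(4-methyl-3,5-dioxocyclohexyl)acetate; 6 allyl methyl carbonate
Product: 7 methyl 2-(cis-4-allyl-4-methyl-3,5-dioxocyclohexyl)acetate (meso; allyl cis to the CH2CO2Me chain; ring carbons are C4–C9 of the target)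
Conditions: Pd(PPh3)4 (2 mol %), THF, 25 °C
Reagents that add atoms: none
Why: Tsuji–Trost C-allylation makes the quaternary C4; attack on the sofa-shaped enolate along the axial line anti to the C7 flap should place the allyl group cis to the equatorial C7 chain (the trans isomer, if formed, is removed by crystallisation).

**Step 4**
Reactants: 7 meso dione
Product: 8 methyl 2-[(1S,3R,4R)-4-allyl-3-hydroxy-4-methyl-5-oxocyclohexyl]acetate (5β-OH, cis to allyl; C9 ketone kept)
Conditions: (S)-2-methyl-CBS-oxazaborolidine (15 mol %), catecholborane (1.1 equiv), toluene, −60 °C; then MeOH, aqueous work-up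
Reagents that add atoms: none
Why: Corey–Bakshi–Shibata reduction distinguishes the two enantiotopic carbonyls (quaternary C4 as large, C6H2 as small substituent) and delivers hydride anti to the axial allyl group at only one of them, so the single new carbinol C5 fixes the absolute sense of C4 and C7.

**Step 5**
Reactants: 8 hydroxy ketone
Product: 9 methyl 2-[(1S,4R)-4-allyl-4-methyl-5-oxocyclohex-2-en-1-yl]acetate (C5=C6 alkene)
Conditions: Burgess reagent (methyl N-(triethylammoniosulfonyl)carbamate), toluene, 70 °C
Reagents that add atoms: none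
Why: syn-Elimination through the sulfamate ester can only go towards C6 because C4 is quaternary, so the desymmetrising oxygen is traded for the C5=C6 alkene with C4 and C7 intact.

**Step 6**
Reactants: 9 ring-A alkene
Product: 10 5α,6α-epoxide of 9 (epoxide oxygen trans to the allyl group and to the C7 chain)
Conditions: mCPBA (1.05 equiv), CH2Cl2, 0 °C
Reagents that add atoms: 3-chloroperoxybenzoic acid (mCPBA), O=C(OO)c1cccc(Cl)c1
Why: Prilezhaev epoxidation should prefer the cis-disubstituted ring alkene over the monosubstituted allyl terminus and approach the α-face, anti to the pseudo-axial allyl group on C4 and to the C7 chain.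

**Step 7**
Reactants: 10 epoxy ester
Product: 11 hydroxy keto lactone (cyclohexanone with C9 ketone, 4β-allyl, 4α-methyl, 5α-OH and a cis-fused γ-lactone 6β-O–C12(=O)–C11H2–C7β)
Conditions: camphorsulfonic acid (10 mol %), water-saturated CH2Cl2, 25 °C
Reagents that add atoms: water, O
Why: Acid-catalysed 5-exo opening of the epoxide at C6 by the ester carbonyl oxygen with inversion (trans-diaxial opening) and loss of methanol gives the cis-fused lactone, setting C6–O β and leaving the 5-OH α, trans to the allyl group.

**Step 8**
Reactants: 11 hydroxy keto lactone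
Product: 12 5α-mesylate of 11
Conditions: MsCl, Et3N, CH2Cl2, 0 °C
Reagents that add atoms: methanesulfonyl chloride, CS(=O)(=O)Cl
Why: Sulfonylation with retention installs the nucleofuge, which is equatorial and antiperiplanar to the C4–C9 bond in the chair that has the allyl group equatorial.

**Step 9**
Reactants: 12 mesylate
Product: 14 8α-bromo ketone (bromine trans to the C7–C11 bond), via trimethylsilyl enol ether 13 (not isolated)
Conditions: TMSOTf, Et3N, CH2Cl2, 0 °C; then NBS, THF, −78 °C
Reagents that add atoms: N-bromosuccinimide, O=C1CCC(=O)N1Br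
Why: Soft enolisation can only go towards C8 (C4 is quaternary) and bromination of the silyl enol ether should occur axially on the α-face, anti to the axial C7–C11 bond.

**Step 10**
Reactants: 14 8α-bromo ketone; 15 (R)-2-methylbutanoic acid
Product: 16 8β-[(R)-2-methylbutanoyloxy] ketone (allyl, mesylate and lactone as in 12)
Conditions: Cs2CO3 (1.0 equiv), DMF, 25 °C
Reagents that add atoms: none
Why: SN2 displacement of the α-bromo ketone by the cesium carboxylate with inversion gives the equatorial 8β-ester, cis to C7–C11; this is also the thermodynamically preferred C8 epimer, and the step brings in the purchased C2′ centre.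

**Step 11**
Reactants: 16 allyl ketone
Product: 17 aldehyde (allyl of 16 cut to C3H2–C2HO)
Conditions: O3, CH2Cl2/MeOH, −78 °C; then Me2S
Reagents that add atoms: ozone, [O-][O+]=O
Why: Ozonolysis with reductive work-up cleaves the only alkene to the C2 aldehyde.

**Step 12**
Reactants: 17 aldehyde; 18 2,3-dibromoprop-1-ene
Product: 20 2-bromoallyl carbinol (chain C3H2–C2H(OH)–C1H2–C10(Br)=C14H2 with C2 arranged as in the target), via trimethylsilyl ether 19 (not isolated)
Conditions: CrCl2 (10 mol %), chiral oxazoline–sulfonamide ligand (12 mol %, the antipode that gives the target arrangement at C2), Et3N (20 mol %), Mn powder, TMSCl, THF, 0 °C; then 1 M HCl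
Reagents that add atoms: none
Why: Catalytic asymmetric chromium-mediated 2-haloallylation (Nozaki–Hiyama type) adds to the aldehyde and leaves the ketone alone; C2 is set by the ligand because the nearest substrate stereocentre is the remote quaternary C4.

**Step 13**
Reactants: 20 2-bromoallyl carbinol
Product: 21 2-O-tert-butyldimethylsilyl ether of 20
Conditions: TBSOTf, 2,6-lutidine, CH2Cl2, −78 °C
Reagents that add atoms: tert-butyldimethylsilyl triflate, CC(C)(C)[Si](C)(C)OS(=O)(=O)C(F)(F)F
Why: Silylation of the only free hydroxyl keeps O2 from displacing the C5 mesylate and from being acylated later.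

**Step 14**
Reactants: 21 vinyl bromide ketone
Product: 22 trans-decalin-9β-ol with exocyclic C10=C14 methylene (ring B = C9, C10, C1, C2, C3, C4 closed; 2β-OTBS, 4α-methyl, 5α-OMs, lactone, 8β-ester)
Conditions: CrCl2 (6 equiv), NiCl2 (2 mol %), DMSO/THF, 25 °C
Reagents that add atoms: none
Why: Zerovalent nickel (from NiCl2 and CrCl2) inserts into the C10–Br bond, transmetallation gives an alkenyl species of trivalent chromium, and this adds to the C9 ketone to form the C9–C10 bond; the closest known reaction type is the intramolecular Nozaki–Hiyama–Kishi addition of vinyl halides to carbonyl groups. The closure is 6-exo-trig and makes ring B, so that C4–C9 becomes the fusion bond of a decalin. The new stereocentre C9 is controlled by ring A: the tether is equatorial on C4 and the axial β-line at C9 is blocked by the axial C7–C11 bond, so attack along the equatorial line should give the trans-fused decalin with the 9-OH axial and β, ring B forming as a chair with the C2 silyloxy group equatorial. The step needs chemoselectivity for the ketone over the lactone, the C8 ester and the mesylate, which the low basicity and nucleophilicity of organochromium reagents secure. The chromium alkoxide is a poor electron donor, so fragmentation is held back until C10 and C11 have been dealt with.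

**Step 15**
Reactants: 22 methylene decalinol
Product: 23 10α-methyl trans-decalin-9β-ol (C10 as in the target)
Conditions: H2 (1 bar), [Ir(cod)(PCy3)(py)]PF6 (5 mol %), CH2Cl2, 25 °C
Reagents that add atoms: none
Why: Hydroxyl-directed hydrogenation: the cationic iridium catalyst bound to the axial 9β-OH delivers H2 to the β-face of the exocyclic alkene, which is also the open face because the axial 4α-methyl shields the other, so the C10 methyl ends α (trans to 9-OH).

**Step 16**
Reactants: 23 decalinol; 24 N,N-dimethylmethyleneiminium iodide (Eschenmoser's salt)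
Product: 25 11-(dimethylaminomethyl) lactone of 23 (C11 epimers, not defined)
Conditions: lithium diisopropylamide (2.2 equiv), THF, −78 °C; then 24, −78 → −40 °C
Reagents that add atoms: none
Why: With C9 a carbinol, the lactone CH2 is the most readily enolised position, and its lithium enolate undergoes Mannich alkylation to give the masked methylene group (the lithium alkoxide at C9 should not fragment at this temperature).

**Step 17**
Reactants: 25 Mannich base
Product: 26 ten-membered (4E)-en-9-one (2-OTBS, 8-ester, 10-methyl, 6,12-lactone with 11-CH2NMe2; C2, C6, C7, C8, C10 as in the target)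
Conditions: KN(SiMe3)2 (1.05 equiv), THF, −78 → 0 °C
Reagents that add atoms: none
Why: Grob (Wharton) fragmentation of the potassium alkoxide breaks the C4–C9 bond antiperiplanar to the equatorial C5–OMs bond, giving the C9 ketone and, stereospecifically, the (E)-C4=C5 alkene (equatorial C3 ends trans to C6) while relieving the 1,3-diaxial methyl/methyl strain.

**Step 18**
Reactants: 26 Mannich base; 2 iodomethane
Product: 28 α-methylene lactone (C11=C13) of the (4E)-en-9-one, via trimethylammonium iodide 27 (not isolated)
Conditions: MeI (10 equiv), CH2Cl2/MeOH, 25 °C; then aqueous NaHCO3, EtOAc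
Reagents that add atoms: none
Why: Quaternisation of the amine and E1cB loss of trimethylamine under bicarbonate unveil the methylene lactone without touching the enolisable ketone.

**Step 19**
Reactants: 28 (4E)-alkene
Product: 29 (4S,5S)-4,5-diol (2-O-TBS; 5-OH free)
Conditions: OsO4 (2 mol %), (DHQ)2PHAL (5 mol %), 4-methylmorpholine N-oxide, acetone/H2O, 0 °C
Reagents that add atoms: 4-methylmorpholine N-oxide, C[N+]1([O-])CCOCC1; water, O
Why: Ligand-accelerated Sharpless-type syn-dihydroxylation should take the electron-rich trisubstituted alkene in preference to the electron-poor methylene lactone; with C3 in the large quadrant of the mnemonic, (DHQ)2PHAL directs attack to the face that gives 4S,5S, and syn addition to the E alkene fixes the relative configuration.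

**Step 20**
Reactants: 29 diol; 30 isobutyric anhydride
Product: 31 2-O-tert-butyldimethylsilyl ether of the target
Conditions: DMAP (10 mol %), pyridine, CH2Cl2, 0 °C
Reagents that add atoms: none
Why: Acylation of the secondary C5 hydroxyl is much faster than that of the tertiary C4 hydroxyl.

**Step 21**
Reactants: 31 silyl ether
Product: 32 CNP0244577.2 (target)
Conditions: HF·pyridine, THF, 0 → 25 °C
Reagents that add atoms: none
Why: Acidic fluoride cleaves the silyl ether under conditions that should not cause acyl migration or addition to the methylene lactone.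

**Compound list**

1 | 2-(3,5-dihydroxyphenyl)acetic acid | OC(=O)Cc1cc(O)cc(O)c1 | starting material
2 | iodomethane | CI | starting material
3 | 2-(3,5-dioxocyclohexyl)acetic acid (formed as its sodium enolate) | OC(=O)CC1CC(=O)CC(=O)C1 | intermediate (not isolated)
4 | 2-(4-methyl-3,5-dioxocyclohexyl)acetic acid | OC(=O)CC1CC(=O)C(C)C(=O)C1 | intermediate
5 | methyl 2-(4-methyl-3,5-dioxocyclohexyl)acetate | COC(=O)CC1CC(=O)C(C)C(=O)C1 | intermediate
6 | allyl methyl carbonate | C=CCOC(=O)OC | starting material
7 | methyl 2-(cis-4-allyl-4-methyl-3,5-dioxocyclohexyl)acetate (meso) | C=CC[C@]1(C)C(=O)C[C@H](CC(=O)OC)CC1=O | intermediate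
8 | methyl 2-[(1S,3R,4R)-4-allyl-3-hydroxy-4-methyl-5-oxocyclohexyl]acetate | C=CC[C@]1(C)[C@H](O)C[C@H](CC(=O)OC)CC1=O | intermediate
9 | methyl 2-[(1S,4R)-4-allyl-4-methyl-5-oxocyclohex-2-en-1-yl]acetate | C=CC[C@]1(C)C=C[C@H](CC(=O)OC)CC1=O | intermediate
10 | 5α,6α-epoxide of 9 | C=CC[C@]1(C)[C@H]2O[C@H]2[C@H](CC(=O)OC)CC1=O | intermediate
11 | hydroxy keto lactone (5α-OH, 6β,7β-cis-fused γ-lactone, 4β-allyl, 4α-methyl, C9 ketone) | O=C1C[C@H]2CC(=O)O[C@H]2[C@H](O)[C@@]1(C)CC=C | intermediate
12 | 5α-mesylate of 11 | O=C1C[C@H]2CC(=O)O[C@H]2[C@H](OS(C)(=O)=O)[C@@]1(C)CC=C | intermediate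
13 | trimethylsilyl enol ether (C8=C9) of 12 | C[Si](C)(C)OC1=C[C@H]2CC(=O)O[C@H]2[C@H](OS(C)(=O)=O)[C@@]1(C)CC=C | intermediate (not isolated)
14 | 8α-bromo ketone | O=C1[C@H](Br)[C@H]2CC(=O)O[C@H]2[C@H](OS(C)(=O)=O)[C@@]1(C)CC=C | intermediate
15 | (R)-2-methylbutanoic acid | CC[C@@H](C)C(=O)O | starting material
16 | 8β-[(R)-2-methylbutanoyloxy] ketone | O=C1[C@@H](OC(=O)[C@H](C)CC)[C@H]2CC(=O)O[C@H]2[C@H](OS(C)(=O)=O)[C@@]1(C)CC=C | intermediate
17 | C2 aldehyde | O=C1[C@@H](OC(=O)[C@H](C)CC)[C@H]2CC(=O)O[C@H]2[C@H](OS(C)(=O)=O)[C@@]1(C)CC=O | intermediate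
18 | 2,3-dibromoprop-1-ene | C=C(Br)CBr | starting material
19 | O-trimethylsilyl ether of 20 | O=C1[C@@H](OC(=O)[C@H](C)CC)[C@H]2CC(=O)O[C@H]2[C@H](OS(C)(=O)=O)[C@@]1(C)C[C@@H](O[Si](C)(C)C)CC(Br)=C | intermediate (not isolated)
20 | 2-bromoallyl carbinol | O=C1[C@@H](OC(=O)[C@H](C)CC)[C@H]2CC(=O)O[C@H]2[C@H](OS(C)(=O)=O)[C@@]1(C)C[C@@H](O)CC(Br)=C | intermediate
21 | 2-O-TBS ether of 20 | O=C1[C@@H](OC(=O)[C@H](C)CC)[C@H]2CC(=O)O[C@H]2[C@H](OS(C)(=O)=O)[C@@]1(C)C[C@@H](O[Si](C)(C)C(C)(C)C)CC(Br)=C | intermediate
22 | trans-decalin-9β-ol with C10=C14 methylene | C=C1C[C@H](O[Si](C)(C)C(C)(C)C)C[C@]2(C)[C@@H](OS(C)(=O)=O)[C@@H]3OC(=O)C[C@@H]3[C@H](OC(=O)[C@H](C)CC)[C@@]12O | intermediate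
23 | 10α-methyl trans-decalin-9β-ol | C[C@H]1C[C@H](O[Si](C)(C)C(C)(C)C)C[C@]2(C)[C@@H](OS(C)(=O)=O)[C@@H]3OC(=O)C[C@@H]3[C@H](OC(=O)[C@H](C)CC)[C@@]12O | intermediate
24 | N,N-dimethylmethyleneiminium iodide | C=[N+](C)C.[I-] | starting material
25 | 11-(dimethylaminomethyl) lactone of 23 (C11 not defined) | C[C@H]1C[C@H](O[Si](C)(C)C(C)(C)C)C[C@]2(C)[C@@H](OS(C)(=O)=O)[C@@H]3OC(=O)C(CN(C)C)[C@@H]3[C@H](OC(=O)[C@H](C)CC)[C@@]12O | intermediate
26 | ten-membered (4E)-en-9-one Mannich base | CN(C)CC1C(=O)O[C@H]2/C=C(\C)C[C@@H](O[Si](C)(C)C(C)(C)C)C[C@H](C)C(=O)[C@@H](OC(=O)[C@H](C)CC)[C@@H]12 | intermediate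
27 | trimethylammonium iodide of 26 | C[N+](C)(C)CC1C(=O)O[C@H]2/C=C(\C)C[C@@H](O[Si](C)(C)C(C)(C)C)C[C@H](C)C(=O)[C@@H](OC(=O)[C@H](C)CC)[C@@H]12.[I-] | intermediate (not isolated)
28 | α-methylene lactone of the (4E)-en-9-one | C=C1C(=O)O[C@H]2/C=C(\C)C[C@@H](O[Si](C)(C)C(C)(C)C)C[C@H](C)C(=O)[C@@H](OC(=O)[C@H](C)CC)[C@@H]12 | intermediate
29 | (4S,5S)-4,5-diol, 2-O-TBS | C=C1C(=O)O[C@@H]2[C@H]1[C@H](OC(=O)[C@H](C)CC)C(=O)[C@@H](C)C[C@H](O[Si](C)(C)C(C)(C)C)C[C@](C)(O)[C@H]2O | intermediate
30 | isobutyric anhydride | CC(C)C(=O)OC(=O)C(C)C | starting material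
31 | 2-O-TBS ether of the target | C=C1C(=O)O[C@@H]2[C@H]1[C@H](OC(=O)[C@H](C)CC)C(=O)[C@@H](C)C[C@H](O[Si](C)(C)C(C)(C)C)C[C@](C)(O)[C@H]2OC(=O)C(C)C | intermediate
32 | CNP0244577.2 | C=C1C(=O)O[C@@H]2[C@H]1[C@H](OC(=O)[C@H](C)CC)C(=O)[C@@H](C)C[C@H](O)C[C@](C)(O)[C@H]2OC(=O)C(C)C | target

**Totals**

Total step count: 21. Longest linear sequence: 21 steps (1 → 32).

**Steps most likely to fail**

Step 14. The alkenylchromium species may add too slowly to the hindered, α-oxygenated ketone, so that protodebromination wins. It may instead attack along the axial line and give the cis ring fusion, or divalent chromium may reductively cleave the α-acyloxy ketone. The fallback sets out from aldehyde 17 and returns at 22. Chiral-phosphoric-acid-catalysed propargylation of 17 with allenylboronic acid pinacol ester should give homopropargylic alcohol F1. TBSOTf/2,6-lutidine then gives silyl ether F2. Nickel-catalysed reductive cyclisation of the alkynyl ketone (Ni(cod)2, PBu3, Et3SiH, THF) forms the same C9–C10 bond through an oxanickelacycle, with hydride delivered to C14, and gives 9-O-triethylsilyl ether F3. AcOH/THF/H2O cleaves the tertiary triethylsilyl ether and returns 22.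

Step 16. During enolate formation the lithium alkoxide may fragment early or take up the neighbouring acyl group, and the mesylate methyl or the 2-methylbutanoate α-position may be deprotonated. The fallback sets out from 23 and returns at 26. TMSOTf/2,6-lutidine caps the tertiary hydroxyl as 9-O-trimethylsilyl ether F4, so no alkoxide is present when the lactone is deprotonated. Lithium diisopropylamide and Eschenmoser's salt then give Mannich base silyl ether F5. One equivalent of Bu4NF in THF at −40 °C removes the tertiary trimethylsilyl group in preference to the secondary TBS ether, and the liberated alkoxide fragments in the same flask to 26.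

Step 19. The ligand's facial preference may oppose the peripheral bias of the macrocyclic alkene and give poor facial selectivity, or the methylene lactone may be oxidised as well.

**Further compounds**

F1 | step 14 | homopropargylic alcohol (chain C3H2–C2H(OH)–C1H2–C10≡C14H on the ring-A ketone of 17) | O=C1[C@@H](OC(=O)[C@H](C)CC)[C@H]2CC(=O)O[C@H]2[C@H](OS(C)(=O)=O)[C@@]1(C)C[C@@H](O)CC#C
F2 | step 14 | 2-O-TBS ether of F1 | O=C1[C@@H](OC(=O)[C@H](C)CC)[C@H]2CC(=O)O[C@H]2[C@H](OS(C)(=O)=O)[C@@]1(C)C[C@@H](O[Si](C)(C)C(C)(C)C)CC#C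
F3 | step 14 | 9-O-triethylsilyl ether of 22 | C=C1C[C@H](O[Si](C)(C)C(C)(C)C)C[C@]2(C)[C@@H](OS(C)(=O)=O)[C@@H]3OC(=O)C[C@@H]3[C@H](OC(=O)[C@H](C)CC)[C@@]12O[Si](CC)(CC)CC
F4 | step 16 | 9-O-trimethylsilyl ether of 23 | C[C@H]1C[C@H](O[Si](C)(C)C(C)(C)C)C[C@]2(C)[C@@H](OS(C)(=O)=O)[C@@H]3OC(=O)C[C@@H]3[C@H](OC(=O)[C@H](C)CC)[C@@]12O[Si](C)(C)C
F5 | step 16 | 9-O-trimethylsilyl ether of 25 (C11 not defined) | C[C@H]1C[C@H](O[Si](C)(C)C(C)(C)C)C[C@]2(C)[C@@H](OS(C)(=O)=O)[C@@H]3OC(=O)C(CN(C)C)[C@@H]3[C@H](OC(=O)[C@H](C)CC)[C@@]12O[Si](C)(C)C
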